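**Strategy.** Ring A of the isoflavone is disconnected across C5–C6 and C4a–C8a. Its oxygens at C6, C7 and C8a, set 1,2,4 around the acyl-bearing C4a, map onto a 4-methoxy-2-silyloxyfuran. A [4+2] addition of that furan to a terminal ynone, followed by opening of the oxygen bridge, should therefore assemble the whole benzenoid ring in one operation, with the C6 hydroxyl free and the C8a oxygen silyl-masked. The ynone partner already holds ring B and a methoxymethylene carbon that becomes C2. Fluoride then unmasks the C8a phenoxide, which closes the pyranone ring C by addition–elimination.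

Key step: step 5

Remark: the methoxymethylene double bond is drawn E (OMe anti to the carbonyl) as expected from O-methylation; its geometry does not affect the outcome, because C2 passes through an sp3 stage in the last step and the target has no stereocentre.

**Route**

Step 1
Reactants: 1 methyl 3,4,5-trimethoxyphenylacetate
Product: 3 methyl (E)-3-methoxy-2-(3,4,5-trimethoxyphenyl)prop-2-enoate, via sodium enolate 2 (not isolated)
Conditions: NaH, HCO2Me, DMF, 0 °C → rt; then Me2SO4, 0 °C → rt
Reagents that add atoms: methyl formate (COC=O); dimethyl sulfate (COS(=O)(=O)OC)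
Why: A crossed Claisen condensation with methyl formate is driven to completion by formation of the stabilised sodium enolate 2, and O-methylation of that enolate by the hard electrophile Me2SO4 in DMF should give the conjugated enol ether, mainly as the E isomer; no stereocentre is formed.

Step 2
Reactants: 3 methyl (E)-3-methoxy-2-(3,4,5-trimethoxyphenyl)prop-2-enoate
Product: 4 (E)-N,3-dimethoxy-N-methyl-2-(3,4,5-trimethoxyphenyl)prop-2-enamide
Conditions: MeNHOMe·HCl, iPrMgCl, THF, −20 → 0 °C
Reagents that add atoms: N,O-dimethylhydroxylamine hydrochloride (CNOC.Cl)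
Why: Aminolysis of the ester by the chloromagnesium amide made in the flask from MeNHOMe·HCl and iPrMgCl (Weinreb amide formation from an ester) should take place at the carbonyl carbon, the β-carbon being deactivated by its methoxy donor; the alkene geometry is untouched.

Step 3
Reactants: 4 (E)-N,3-dimethoxy-N-methyl-2-(3,4,5-trimethoxyphenyl)prop-2-enamide; 5 ethynylmagnesium bromide
Product: 7 (E)-1-methoxy-2-(3,4,5-trimethoxyphenyl)pent-1-en-4-yn-3-one, via magnesium alkoxide adduct 6 (not isolated)
Conditions: HC≡CMgBr, THF, 0 °C → rt; inverse quench into cold aq. NaHSO4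
Reagents that add atoms: ethynylmagnesium bromide 5 (C#C[Mg]Br)
Why: Weinreb ketone synthesis: the N-methoxy group holds magnesium in a five-membered chelate (6) that does not collapse until the quench, so a single acetylide is delivered, and pouring into cold acid protonates the released amine before it can add to the ynone.

Step 4
Reactants: 8 methyl tetronate (4-methoxyfuran-2(5H)-one)
Product: 9 tert-butyl[(4-methoxyfuran-2-yl)oxy]dimethylsilane
Conditions: TBSOTf, Et3N, CH2Cl2, 0 °C; pentane, filtration, used at once
Reagents that add atoms: tert-butyldimethylsilyl trifluoromethanesulfonate (CC(C)(C)[Si](C)(C)OS(=O)(=O)C(F)(F)F)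
Why: Soft enolisation: O-silylation of the lactone carbonyl followed by γ-deprotonation with Et3N turns the butenolide into the aromatic 2-silyloxyfuran (silyl dienol ether formation), with no stereocentre involved.

Step 5
Reactants: 7 (E)-1-methoxy-2-(3,4,5-trimethoxyphenyl)pent-1-en-4-yn-3-one; 9 tert-butyl[(4-methoxyfuran-2-yl)oxy]dimethylsilane
Product: 11 (E)-1-[2-(tert-butyldimethylsilyloxy)-5-hydroxy-4-methoxyphenyl]-3-methoxy-2-(3,4,5-trimethoxyphenyl)prop-2-en-1-one, via oxanorbornadiene 10 (not isolated)
Conditions: PhMe, 0 °C → 40 °C
Reagents that add atoms: none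
Why: The furan behaves as a cyclic, doubly oxygenated diene whose C5 terminus, made nucleophilic by the ring oxygen, the C4 methoxy group and the vinylogous silyloxy group, bonds to the unsubstituted alkyne carbon while furan C2 bonds to the acyl-bearing carbon, either in a concerted asynchronous [4+2] or by Mukaiyama–Michael addition and aldol-type closure of the allenolate onto the silyloxocarbenium ion, giving oxanorbornadiene 10. The closest known reaction type is the Diels–Alder addition of 2-silyloxyfurans to acetylenic esters and ketones with aromatising ring opening to hydroquinone monosilyl ethers. Ring A, the only ring closed, is formed by this intermolecular [4+2], which makes C5–C6 and C4a–C8a; the bridge C–O bond at the ketal-like silyloxy bridgehead then ionises and loss of the other bridgehead proton aromatises the ring, so the bridge oxygen ends as the free C6 hydroxyl and the silyl ether stays on C8a. No stereocentre survives, since the two bridgehead centres of racemic 10 are erased on aromatisation. The step needs the right orientation of addition and reaction at the alkyne, not at the methoxyvinyl ketone; the first is secured by the match of the most nucleophilic furan carbon with the β-carbon of the ynone, the second because the enol-ether carbon is donor-substituted, more hindered and far less electrophilic.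

Step 6
Reactants: 11 (E)-1-[2-(tert-butyldimethylsilyloxy)-5-hydroxy-4-methoxyphenyl]-3-methoxy-2-(3,4,5-trimethoxyphenyl)prop-2-en-1-one
Product: 13 6-hydroxy-7-methoxy-3-(3,4,5-trimethoxyphenyl)-4H-chromen-4-one, via tetrabutylammonium phenoxide 12 (not isolated)
Conditions: Bu4NF, THF, 0 °C → rt; then AcOH
Reagents that add atoms: none
Why: Fluoride cleaves the aryl silyl ether, and the resulting C8a phenoxide adds to the β-carbon of the methoxyvinyl ketone (6-endo oxa-Michael addition) and expels methoxide by E1cB elimination, the addition–elimination that closes the pyranone ring in standard isoflavone syntheses; nothing stereogenic remains.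

**Compound list**

1 | methyl 3,4,5-trimethoxyphenylacetate | COC(=O)Cc1cc(OC)c(OC)c(OC)c1 | starting material
2 | sodium enolate of methyl 3-oxo-2-(3,4,5-trimethoxyphenyl)propanoate (enolate geometry not fixed) | [Na+].[O-]C=C(C(=O)OC)c1cc(OC)c(OC)c(OC)c1 | intermediate
3 | methyl (E)-3-methoxy-2-(3,4,5-trimethoxyphenyl)prop-2-enoate | CO/C=C(/C(=O)OC)c1cc(OC)c(OC)c(OC)c1 | intermediate
4 | (E)-N,3-dimethoxy-N-methyl-2-(3,4,5-trimethoxyphenyl)prop-2-enamide | CO/C=C(/C(=O)N(C)OC)c1cc(OC)c(OC)c(OC)c1 | intermediate
5 | ethynylmagnesium bromide | C#C[Mg]Br | starting material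
6 | bromomagnesium (E)-5-methoxy-3-[methoxy(methyl)amino]-4-(3,4,5-trimethoxyphenyl)pent-4-en-1-yn-3-olate (racemic at C3) | CO/C=C(/C(O[Mg]Br)(C#C)N(C)OC)c1cc(OC)c(OC)c(OC)c1 | intermediate
7 | (E)-1-methoxy-2-(3,4,5-trimethoxyphenyl)pent-1-en-4-yn-3-one | CO/C=C(/C(=O)C#C)c1cc(OC)c(OC)c(OC)c1 | intermediate
8 | methyl tetronate (4-methoxyfuran-2(5H)-one) | COC1=CC(=O)OC1 | starting material
9 | tert-butyl[(4-methoxyfuran-2-yl)oxy]dimethylsilane | COc1coc(O[Si](C)(C)C(C)(C)C)c1 | intermediate
10 | (E)-1-[1-(tert-butyldimethylsilyloxy)-5-methoxy-7-oxabicyclo[2.2.1]hepta-2,5-dien-2-yl]-3-methoxy-2-(3,4,5-trimethoxyphenyl)prop-2-en-1-one (racemic; the two bridgehead configurations are mutually fixed by the bicycle) | CO/C=C(/C(=O)C1=CC2OC1(O[Si](C)(C)C(C)(C)C)C=C2OC)c1cc(OC)c(OC)c(OC)c1 | intermediate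
11 | (E)-1-[2-(tert-butyldimethylsilyloxy)-5-hydroxy-4-methoxyphenyl]-3-methoxy-2-(3,4,5-trimethoxyphenyl)prop-2-en-1-one | CO/C=C(/C(=O)c1cc(O)c(OC)cc1O[Si](C)(C)C(C)(C)C)c1cc(OC)c(OC)c(OC)c1 | intermediate
12 | tetrabutylammonium 4-hydroxy-5-methoxy-2-[(E)-3-methoxy-2-(3,4,5-trimethoxyphenyl)prop-2-enoyl]phenolate | CO/C=C(/C(=O)c1cc(O)c(OC)cc1[O-])c1cc(OC)c(OC)c(OC)c1.CCCC[N+](CCCC)(CCCC)CCCC | intermediate
13 | 6-hydroxy-7-methoxy-3-(3,4,5-trimethoxyphenyl)-4H-chromen-4-one | COc1cc2occ(-c3cc(OC)c(OC)c(OC)c3)c(=O)c2cc1O | target

**Step count**

Total steps: 6. Longest linear sequence: 5 steps (1 → 3 → 4 → 7 → 11 → 13); the furan 9 is made in one step on the side.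

**Steps most likely to fail**

1. Step 5. The addition may stop after the first C–C bond, with silyl transfer leaving an open-chain Michael adduct. The moisture-sensitive furan may also be protodesilylated, or the ynone may oligomerise, before the cycloaddition takes place. The fallback gives up the cycloaddition and brings ring A in preformed, setting out from 1 and coming back at 13. Saponification of 1 (LiOH, THF/H2O) would give 3,4,5-trimethoxyphenylacetic acid F1. Friedel–Crafts acylation of commercial 2-methoxybenzene-1,4-diol (COc1cc(O)ccc1O) with F1 in BF3·OEt2, at the carbon para to the methoxy group and ortho to a hydroxyl, would give the deoxybenzoin 1-(2,5-dihydroxy-4-methoxyphenyl)-2-(3,4,5-trimethoxyphenyl)ethan-1-one F2. One-carbon ring closure of F2 with DMF, BF3·OEt2 and MsCl would install C2 and give 13.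

2. Step 3. The push–pull amide may react sluggishly with the weakly nucleophilic magnesium acetylide, and the liberated N,O-dimethylhydroxylamine may add to the unsubstituted ynone terminus during the quench. The fallback carries the alkyne in masked form and unveils it separately, setting out from 4 and coming back at 7. Addition of lithium (trimethylsilyl)acetylide (Me3SiC≡CH, n-BuLi, THF, −78 °C) to 4 would give (E)-1-methoxy-2-(3,4,5-trimethoxyphenyl)-5-(trimethylsilyl)pent-1-en-4-yn-3-one F3, whose silylated terminus resists conjugate addition. Mild C-desilylation (Na2B4O7·10H2O, MeOH/H2O, rt) would then give 7.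

3. Step 2. The magnesium amide may attack the β-carbon and displace methoxide by conjugate addition–elimination, or acyl substitution at the hindered, donor-deactivated ester may stall. The fallback replaces metal-amide aminolysis by activation of the free acid, setting out from 3 and coming back at 4. Saponification (LiOH, THF/MeOH/H2O) would give (E)-3-methoxy-2-(3,4,5-trimethoxyphenyl)prop-2-enoic acid F4. Carbodiimide coupling with the neutral amine (MeNHOMe·HCl, EDC·HCl, HOBt, iPr2NEt, CH2Cl2) would then give 4.

Further compounds
F1 | step 5 | 3,4,5-trimethoxyphenylacetic acid | OC(=O)Cc1cc(OC)c(OC)c(OC)c1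
F2 | step 5 | 1-(2,5-dihydroxy-4-methoxyphenyl)-2-(3,4,5-trimethoxyphenyl)ethan-1-one | COc1cc(O)c(C(=O)Cc2cc(OC)c(OC)c(OC)c2)cc1O
F3 | step 3 | (E)-1-methoxy-2-(3,4,5-trimethoxyphenyl)-5-(trimethylsilyl)pent-1-en-4-yn-3-one | CO/C=C(/C(=O)C#C[Si](C)(C)C)c1cc(OC)c(OC)c(OC)c1
F4 | step 2 | (E)-3-methoxy-2-(3,4,5-trimethoxyphenyl)prop-2-enoic acid | CO/C=C(/C(=O)O)c1cc(OC)c(OC)c(OC)c1
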